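**Target:** (3S,4R,5S)-5-[(R)-(3,4-dimethoxyphenyl)(hydroxy)methyl]-4-(4-methoxyphenyl)oxolan-3-ol; the three ring substituents are all cis.

**Retrosynthetic overview**
1. The oxolane (the only ring) is formed last: the O1–C5 bond is made by 5-exo opening of a trans-(R,R) aryl epoxide by the primary OH of an acyclic 1,2-diol, with inversion at C5 and the benzylic carbinol untouched.
2. That epoxide comes from a reagent-controlled Shi epoxidation of the (E)-styrene unit of a 3-anisyl-5-aryl-pent-4-ene-1,2-diol.
3. The diol is cut between the anisyl-bearing carbon and the styrenyl carbon: an anisyl glycidol plus an (E)-styrenylboronic acid, joined by a boron-tethered, stereoretentive epoxide alkenylation (new step).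
4. The glycidol comes from Shi epoxidation of 4-methoxycinnamyl alcohol (first stereocentres, catalytic); the boronic acid comes from hydroboration of 3,4-dimethoxyphenylacetylene.

Assumption: catalysts, reagents and solvents are bought and carry no compound numbers; only skeleton-contributing materials, intermediates and the target are numbered.

**Step 1**
Reactants: 1 (E)-3-(4-methoxyphenyl)prop-2-en-1-ol (4-methoxycinnamyl alcohol)
Product: 2 [(2R,3R)-3-(4-methoxyphenyl)oxiran-2-yl]methanol
Conditions: D-fructose-derived Shi ketone (1,2:4,5-di-O-isopropylidene-β-D-erythro-2,3-hexodiulo-2,6-pyranose, 30 mol%), Oxone, K2CO3, Bu4NHSO4 (cat.), MeCN–DMM/aq. Na2B4O7–EDTA buffer (pH 10.5), 0 °C; Et3N-deactivated silica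
Reagents that add atoms: Oxone (potassium peroxymonosulfate), [K+].[O-]S(=O)(=O)OO
Why: Shi asymmetric epoxidation, in which the chiral dioxirane delivers oxygen through a spiro transition state to the olefin face that gives the (R,R)-trans-epoxide (same sense as (R,R)-trans-β-methylstyrene oxide), and the pH 10.5 medium preserves the acid-labile p-anisyl epoxide.

**Step 2**
Reactants: 3 4-ethynyl-1,2-dimethoxybenzene
Product: 5 [(E)-2-(3,4-dimethoxyphenyl)ethenyl]boronic acid, via catechol alkenylboronate 4 (not isolated)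
Conditions: catecholborane (1.1 equiv), neat, 70 °C; then H2O, rt; recrystallise
Reagents that add atoms: catecholborane, B1Oc2ccccc2O1; water, O
Why: Brown hydroboration of a terminal alkyne is syn and anti-Markovnikov, so only the (E)-alkenylboronate forms, and hydrolysis releases the crystalline boronic acid.

**Step 3**
Reactants: 2 [(2R,3R)-3-(4-methoxyphenyl)oxiran-2-yl]methanol; 5 [(E)-2-(3,4-dimethoxyphenyl)ethenyl]boronic acid
Product: 8 (2S,3R,4E)-5-(3,4-dimethoxyphenyl)-3-(4-methoxyphenyl)pent-4-ene-1,2-diol, via boronic monoester 6 (not isolated), via cyclic borate 7 (not isolated)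
Conditions: 5 (1.3 equiv), 4 Å MS, CH2Cl2, rt, 1 h; then HFIP (10 vol%), −40 → 0 °C; aq. NaHCO3/MeOH work-up
Reagents that add atoms: none
Why: Proposed new method: hydroxyl-tethered, stereoretentive benzylic alkenylation of a 2,3-epoxy alcohol by an alkenylboronic acid – the primary OH of 2 esterifies 5 (giving 6), the tethered boron chelates the oxirane oxygen (the O1/epoxide-O activation mode that makes Ti(OiPr)4-mediated openings C3-selective), the p-anisyl-stabilised benzylic C–O bond ionises as boron becomes a tetracoordinate dioxaborolane ate complex, and the electron-rich styrenyl group migrates from boron to the benzylic carbon through a five-membered transition state on the face the oxygen has just left (retention; the A1,3-minimised cation conformer and least-motion delivery coincide), which gives the anti aryl/hydroxyl relationship needed for the cis-3,4 ring pattern, keeps the E-alkene and leaves borate 7 for hydrolysis; the closest known reaction types are the Petasis borono-Mannich reaction of α-hydroxy aldehydes, metal-free benzylic opening of aryl epoxides by organotrifluoroborates, and syn-opening of aryl oxiranes by aryl borates.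

**Step 4**
Reactants: 8 (2S,3R,4E)-5-(3,4-dimethoxyphenyl)-3-(4-methoxyphenyl)pent-4-ene-1,2-diol
Product: 10 (3S,4R,5S)-5-[(R)-(3,4-dimethoxyphenyl)(hydroxy)methyl]-4-(4-methoxyphenyl)oxolan-3-ol, via epoxy diol 9 (not isolated)
Conditions: Shi ketone (D-fructose-derived, 30 mol%), Oxone, K2CO3, Bu4NHSO4, MeCN–DMM/aq. borate–EDTA buffer (pH 10.5), 0 °C; then aq. KOH to pH ≈ 13, 0 °C → rt
Reagents that add atoms: Oxone (potassium peroxymonosulfate), [K+].[O-]S(=O)(=O)OO
Why: Shi epoxidation under catalyst control (the E-alkene has only a weak allylic bias) gives the (R,R)-epoxide, and the primary alkoxide then opens it 5-exo-tet at the non-benzylic carbon with inversion (oxolane C5 = S, cis to the anisyl group) while the benzylic C–O bond is retained (carbinol = R), the basic medium suppressing SN1 opening at the benzylic carbon.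

**Compound list**
1 | (E)-3-(4-methoxyphenyl)prop-2-en-1-ol | COc1ccc(/C=C/CO)cc1 | starting material
2 | [(2R,3R)-3-(4-methoxyphenyl)oxiran-2-yl]methanol | COc1ccc([C@H]2O[C@@H]2CO)cc1 | intermediate
3 | 4-ethynyl-1,2-dimethoxybenzene | COc1ccc(C#C)cc1OC | starting material
4 | 2-[(E)-2-(3,4-dimethoxyphenyl)ethenyl]-1,3,2-benzodioxaborole | COc1ccc(/C=C/B2Oc3ccccc3O2)cc1OC | intermediate
5 | [(E)-2-(3,4-dimethoxyphenyl)ethenyl]boronic acid | COc1ccc(/C=C/B(O)O)cc1OC | intermediate
6 | [(E)-2-(3,4-dimethoxyphenyl)ethenyl]boronic acid mono{[(2R,3R)-3-(4-methoxyphenyl)oxiran-2-yl]methyl} ester | COc1ccc([C@H]2O[C@@H]2COB(O)/C=C/c2ccc(OC)c(OC)c2)cc1 | intermediate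
7 | (4S)-4-[(1R,2E)-3-(3,4-dimethoxyphenyl)-1-(4-methoxyphenyl)prop-2-en-1-yl]-1,3,2-dioxaborolan-2-ol | COc1ccc([C@H]([C@H]2COB(O)O2)/C=C/c2ccc(OC)c(OC)c2)cc1 | intermediate
8 | (2S,3R,4E)-5-(3,4-dimethoxyphenyl)-3-(4-methoxyphenyl)pent-4-ene-1,2-diol | COc1ccc([C@H]([C@H](O)CO)/C=C/c2ccc(OC)c(OC)c2)cc1 | intermediate
9 | (2S,3R)-3-[(2R,3R)-3-(3,4-dimethoxyphenyl)oxiran-2-yl]-3-(4-methoxyphenyl)propane-1,2-diol | COc1ccc([C@H]([C@H](O)CO)[C@H]2O[C@@H]2c2ccc(OC)c(OC)c2)cc1 | intermediate
10 | (3S,4R,5S)-5-[(R)-(3,4-dimethoxyphenyl)(hydroxy)methyl]-4-(4-methoxyphenyl)oxolan-3-ol | COc1ccc([C@H]2[C@@H]([C@H](O)c3ccc(OC)c(OC)c3)OC[C@H]2O)cc1 | target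

**Step count:** 4 steps in total; longest linear sequence 3 steps (1 → 2 → 8 → 10).

**Steps most likely to fail**

*Step 3 (the new step).* The risks are hydroxyl or HFIP transfer instead of alkenyl transfer, Meinwald rearrangement of the anisyl epoxide, and untethered attack that would erode the retention. The fallback uses known chemistry only; it sets out from 1 and comes back at 8. Pd-catalysed borylation of the allylic alcohol 1 with B2pin2 (Pd(MeCN)4(BF4)2 cat., DMSO–MeOH) gives 2-[(E)-3-(4-methoxyphenyl)prop-2-en-1-yl]-4,4,5,5-tetramethyl-1,3,2-dioxaborolane F1. Chiral phosphoric acid-catalysed allylboration of commercial (tert-butyldimethylsilyloxy)acetaldehyde with F1 ((S)-TRIP, 5 mol%, toluene, −30 °C) proceeds through a closed chair transition state, so the E-boronate gives the anti product, and the catalyst is chosen for Si-face addition. This gives (2S,3R)-1-[(tert-butyldimethylsilyl)oxy]-3-(4-methoxyphenyl)pent-4-en-2-ol F2. TBAF in THF removes the silyl group to give (2S,3R)-3-(4-methoxyphenyl)pent-4-ene-1,2-diol F3. Cross-metathesis of F3 with 3,4-dimethoxystyrene (Grubbs II, CH2Cl2, 40 °C) installs the (E)-styrene and gives 8.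

*Step 4.* The risks are SN1 opening of the electron-rich aryl epoxide at the benzylic carbon in the aqueous medium (6-endo or hydrolysis products) and a slow cyclisation to the crowded all-cis ring. The fallback separates oxidation from ring closure; it sets out from 8 and comes back at 10. Selective silylation of the primary hydroxyl (TBSCl, imidazole, CH2Cl2, 0 °C) gives (2S,3R,4E)-1-[(tert-butyldimethylsilyl)oxy]-5-(3,4-dimethoxyphenyl)-3-(4-methoxyphenyl)pent-4-en-2-ol F4. Shi epoxidation of F4 with the same ketone, with isolation on Et3N-deactivated silica, gives (2S,3R)-1-[(tert-butyldimethylsilyl)oxy]-3-[(2R,3R)-3-(3,4-dimethoxyphenyl)oxiran-2-yl]-3-(4-methoxyphenyl)propan-2-ol F5. TBAF in dry THF then unmasks the primary alkoxide under aprotic basic conditions, and it closes 5-exo onto the epoxide to give 10.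

*Step 1.* The risk is loss of the acid-labile p-anisyl glycidol during reaction or isolation, or insufficient ee on the free allylic alcohol. The fallback sets out from 1 and comes back at 2 with no new compound: Sharpless asymmetric epoxidation (Ti(OiPr)4 5–10 mol%, D-(−)-diisopropyl tartrate, TBHP, 4 Å MS, CH2Cl2, −20 °C, non-acidic quench). Here the allylic hydroxyl directs a Ti–tartrate-bound peroxide, and the D-tartrate gives the same (2R,3R)-epoxy alcohol.

**Further compounds**
F0 | step 1 | none | none
F1 | step 3 | 2-[(E)-3-(4-methoxyphenyl)prop-2-en-1-yl]-4,4,5,5-tetramethyl-1,3,2-dioxaborolane | COc1ccc(/C=C/CB2OC(C)(C)C(C)(C)O2)cc1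
F2 | step 3 | (2S,3R)-1-[(tert-butyldimethylsilyl)oxy]-3-(4-methoxyphenyl)pent-4-en-2-ol | COc1ccc([C@H]([C@H](O)CO[Si](C)(C)C(C)(C)C)C=C)cc1
F3 | step 3 | (2S,3R)-3-(4-methoxyphenyl)pent-4-ene-1,2-diol | COc1ccc([C@H]([C@H](O)CO)C=C)cc1
F4 | step 4 | (2S,3R,4E)-1-[(tert-butyldimethylsilyl)oxy]-5-(3,4-dimethoxyphenyl)-3-(4-methoxyphenyl)pent-4-en-2-ol | COc1ccc([C@H]([C@H](O)CO[Si](C)(C)C(C)(C)C)/C=C/c2ccc(OC)c(OC)c2)cc1
F5 | step 4 | (2S,3R)-1-[(tert-butyldimethylsilyl)oxy]-3-[(2R,3R)-3-(3,4-dimethoxyphenyl)oxiran-2-yl]-3-(4-methoxyphenyl)propan-2-ol | COc1ccc([C@H]([C@H](O)CO[Si](C)(C)C(C)(C)C)[C@H]2O[C@@H]2c2ccc(OC)c(OC)c2)cc1
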